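## Structural features

The target is (2S)-5,3',4'-trihydroxy-7-methoxy-8-(3-methylbut-2-enyl)flavanone: a benzene ring A fused through C4a–C8a to a dihydropyran-4-one ring C, with a catechol ring B on C2. The only stereocentre is C2 (S); it is benzylic, bears O1 and lies β to the C4 ketone, so it can be lost by base-induced β-elimination of the O1 phenoxide (ring opening and reclosure) or by acid ionisation of the C2–O1 bond when ring B is electron-rich. Ring A is a fully differentiated phloroglucinol: O5 is a free phenol chelated to C4=O, O7 is a methyl ether, O8a is the ring oxygen O1, and C8, between C7 and C8a, carries the prenyl group, so that only C6 is a CH. The fragile groups are the trisubstituted prenyl alkene (protonation, hydration, cyclisation onto a neighbouring free phenol, no tolerance of hydrogenation), the oxidisable catechol and the stereocentre itself. The real difficulty is not ring C but the regiochemistry of ring A, because classical polyphenol chemistry distinguishes poorly between C6 and C8 and between the three oxygens. The key step exploits the fact that C8(prenyl)–C8a(O) is a two-carbon ynol ether unit while C7(O), C4a(H), C5(O) and C6(H) are the four carbons of a 3-alkoxy vinylketene, so joining the two writes the whole pattern of ring A, each oxygen with a different substituent.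

## Logic of the disconnections

**25 to 24.** The two O–acetyl bonds on ring B are cut last. Acetates keep ring B electron-poor, which protects the C2–O1 bond against ionisation in every acidic step and shields the catechol from oxidation. The forward step must remove them without base, because base would open ring C and racemise C2.

**24 to 23.** The O5–isopropyl bond is cut. A secondary alkyl ether peri to C4=O can be cleaved by a chelating Lewis acid at low temperature, which distinguishes O5 from the methyl ether at O7. The forward step must leave the prenyl alkene, the acetates and the O7 methyl ether untouched.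

**23 to 21 (through 22).** The C4–C4a bond is cut, opening ring C to an acyclic aryloxy acid. C4a is the only free carbon ortho to O1 and is activated by O1, O5 and O7, so the acylation has one possible outcome and does not touch C2. The forward step must acylate faster than the acid medium attacks the prenyl group.

**21 to 20.** The O–allyl bond of the ester is cut. The acid has to be liberated without hydroxide, which would cleave the aryl acetates and could eliminate the β-aryloxy group. This demands a neutral, palladium-catalysed deprotection.

**20 to 14 and 19.** The O1–C2 bond is cut, dividing the molecule into the ring A phenol and a three-carbon ring B unit. The stereocentre is made in the small fragment and transferred with inversion. The forward step needs substitution at the carbinol carbon to outrun elimination toward the ester and ionisation.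

**19 to 18 to 15.** First the carbinol C–H bond is cut (ketone reduction), then the C–C bond between the aroyl carbon and the acetate unit. This leads back to a commercial benzoic acid. The forward steps need catalyst-controlled facial selectivity and conditions that spare aryl acetates.

**14 to 13 to 12.** The O8a–Si bond and the O7–CH3 bond are cut. In 12 the only free phenol is O7 and O8a is silylated, so methylation followed by desilylation places the methyl group and frees the coupling oxygen without any selectivity problem. The forward steps need a base-stable silyl ether and a non-acidic desilylation, since the freed phenol sits next to the prenyl group.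

**12 to 2 and 7 (through 8, 9, 10, 11).** The C7–C8, C4a–C8a and C6–C7 bonds are cut, so the whole of ring A falls into two small achiral fragments. Tracing the atoms (ketene carbon to C7, alkyne carbons to C8 and C8a, remaining cyclobutenone carbons to C4a, C5, C6) reproduces 12 exactly; no structural correction was needed. The forward step needs a regioselective [2+2] addition, preference for the alkyne over the prenyl alkene, and thermal stability of both partners.

**7 to 3 and 4 (through 5, 6); 2 to 1.** In 7 the O–Si bond and the alkyne C–C bond formed by one-carbon homologation are cut, leading to a commercial ester and chlorosilane. In 2 the O–alkyl bond at C3 is exchanged; the isopropyl group is chosen because it makes the late O5 cleavage fast at low temperature. The forward steps need carbonyl addition to beat enolisation of the β,γ-unsaturated ester, and alkoxy exchange to beat ring cleavage.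

## Other disconnections considered

**Alternative 1:** The cut is at C4a–C5 and C8–C8a, building ring A last on an intact ring C.

- *Forward step:* the trioxygenated diene A3 adds across the C5=C6 bond of the bromodihydropyranone A2; loss of hydrogen bromide and methanol aromatises the adduct to A1.
- *In favour:* it is the most convergent plan. A1 is one desilylation from the target, and C2 could be set catalytically when A2 is made. The regiochemistry of ring A is again dictated by fragment substituents, so on that point it is the equal of the chosen plan. On step economy it is probably the better.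
- *Against:* A2 is a vinylogous ester and a poor dienophile for an electron-rich diene, and the bromine helps only partly. The reacting terminus of A3 carries the prenyl-bearing methylene, which slows the cycloaddition and demands one diene geometry. Forcing conditions expose C2 of A2, which bears an electron-rich silyloxyaryl group, to ring opening. The aromatisation also releases acid next to a prenyl group and silyl ethers.
- *Comparison:* the chosen cascade pairs an electrophilic ketene with a nucleophilic ynol ether, a matched pair, whereas Alternative 1 pairs two donors. The chosen plan also introduces C2 after ring A exists, instead of carrying it through the riskiest step.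

**Alternative 2:** The cut is at O1–C8a.

- *Forward step:* KN(SiMe3)2 deprotonates the β-hydroxy ketone A5 and the alkoxide displaces the fluoride ortho to the ketone by addition–elimination, giving A4.
- *In favour:* no bond to C2 is formed or broken, so the configuration is retained and there is no inversion step that can leak. The closure is acid-free, which suits the prenyl group; on acid sensitivity it is better than the ring C closure of the chosen plan.
- *Against:* the fluoroarene carries two oxygen donors and is activated by a single ortho carbonyl. The potassium aldolate of A5 can fragment by retro-aldol or dehydrate, and A4 can open by β-elimination under the same base, so the configuration is at risk from the base instead of from acid. A5 needs a pentasubstituted fluoroarene assembled by successive directed metalations, which returns the ring A problem to classical arene chemistry. An enantioselective aldol of an aryl methyl ketone is also less dependable than a ketone reduction.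
- *Comparison:* the end game from A4 (desilylation, acidic removal of two acetals) is about as long as that of the chosen plan, so there the two are equal. The route to A5 should be longer than the two-fragment benzannulation.

**Alternative 3:** The cut is at C4–C4a.

- *Forward step:* the aryloxy acid A7 is converted by (CF3CO)2O into its mixed anhydride, which acylates C4a to give A6.
- *In favour:* there is only one free ortho position, C2 is not involved, and all three acetates of A6 fall in one final operation. That makes the end game one step shorter than in the chosen plan, and on that point it is the better. The closure itself is the same bond formation that the chosen plan uses in step 10, so there the two are equal.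
- *Against:* as the strategic step it leaves the main problem unsolved. The ring A part of A7, with acetoxy, methoxy and prenyl groups in defined positions, would have to come from C-prenylation and stepwise differentiation of a symmetrical triphenol. A 5-acetoxy group makes C4a less nucleophilic than a 5-alkoxy group does, and a phenolic acetate on ring A can migrate during the etherification that builds A7.
- *Comparison:* the chosen plan amounts to this closure fed by a regiodefined arene. It is longer at the end but should be shorter and cleaner at the start.

Key step: step 3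

Assumption: in step 7 the (R,R)-configured catalyst is taken to give the (R)-alcohol, as it does for simple aryl ketones with the same priority order; should the sense be opposite, the (S,S)-ligand would be used.

## Route

Step 1
Reactants: 1 3-ethoxycyclobut-2-en-1-one
Product: 2 3-isopropoxycyclobut-2-en-1-one
Conditions: i-PrOH (large excess), TsOH·H2O (cat.), 40 °C, repeated concentration from fresh i-PrOH
Reagents that add atoms: 2-propanol, CC(C)O
Why: Acid-catalysed alkoxy exchange of a vinylogous ester by addition–elimination at C3, driven by excess 2-propanol and removal of ethanol; the secondary alkyl group is installed here so that O5 can later be freed at low temperature.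

Step 2
Reactants: 3 ethyl 4-methylpent-3-enoate; 4 chlorotriisopropylsilane
Product: 7 triisopropyl[(5-methylhex-4-en-1-yn-1-yl)oxy]silane, via dibromo enolate 5 (not isolated), via ynolate 6 (not isolated)
Conditions: CH2Br2, LiTMP, THF, −78 °C; 3; n-BuLi, −78 → 0 °C; 4, −78 °C → rt
Reagents that add atoms: dibromomethane, BrCBr
Why: Kowalski ester homologation: LiCHBr2 adds to the ester carbonyl and the adduct collapses to enolate 5; bromine–lithium exchange and 1,2-shift of the alkyl group with loss of LiBr give ynolate 6. The bulky chlorosilane 4 should trap 6 on oxygen and not on carbon; the weakly basic carbenoid at −78 °C is expected to add before it enolises the ester.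

Step 3
Reactants: 2 3-isopropoxycyclobut-2-en-1-one; 7 triisopropyl[(5-methylhex-4-en-1-yn-1-yl)oxy]silane
Product: 12 5-isopropoxy-2-(3-methylbut-2-enyl)-3-(triisopropylsilyloxy)phenol, via vinylketene 8 (not isolated), via vinylcyclobutenone 9 (not isolated), via dienylketene 10 (not isolated), via cyclohexadienone 11 (not isolated)
Conditions: toluene (degassed), 80 → 110 °C, sealed tube, 7 in slight excess
Reagents that add atoms: none
Why: Heating opens 2 by a four-electron electrocyclic reaction to vinylketene 8, whose ketene C=C adds [2+2] to the electron-rich ynol ether 7 to give vinylcyclobutenone 9 (C7–C8 and C4a–C8a formed). A second four-electron opening gives dienylketene 10, a disrotatory six-electron electrocyclisation closes ring A at C6–C7 to cyclohexadienone 11, and tautomerisation delivers phenol 12. The closest known reaction type is the Danheiser benzannulation of cyclobutenones with trialkylsilyloxyalkynes, which gives resorcinol monosilyl ethers with the same placement of OH, alkyne substituent and silyloxy group. No stereocentre is formed. The step needs regioselectivity in the [2+2] addition, and the polarisation of 7 supplies it: the prenyl-bearing carbon is the nucleophilic end and bonds to the ketene carbonyl carbon (future C7), so the prenyl group ends between the new hydroxyl and the silyl ether. It also needs preference for the alkyne over the prenyl alkene, secured by the far higher nucleophilicity of the ynol ether, and silicon must stay on oxygen, which the bulky triisopropylsilyl group favours. A slight excess of 7 keeps 8 from acylating the product phenol.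

Step 4
Reactants: 12 5-isopropoxy-2-(3-methylbut-2-enyl)-3-(triisopropylsilyloxy)phenol
Product: 13 triisopropyl[5-isopropoxy-3-methoxy-2-(3-methylbut-2-enyl)phenoxy]silane
Conditions: MeI, K2CO3, acetone, 50 °C
Reagents that add atoms: iodomethane, CI
Why: Williamson methylation of the only free phenol (O7); the hindered aryl silyl ether should be stable to K2CO3 in an aprotic solvent, and the base cannot harm the prenyl group.

Step 5
Reactants: 13 triisopropyl[5-isopropoxy-3-methoxy-2-(3-methylbut-2-enyl)phenoxy]silane
Product: 14 5-isopropoxy-3-methoxy-2-(3-methylbut-2-enyl)phenol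
Conditions: Bu4NF, AcOH, THF, 0 °C
Reagents that add atoms: none
Why: Fluoride cleavage of the aryl silyl ether frees O8a; the acetic acid buffer avoids a free phenoxide, and no acid strong enough to cyclise the phenol onto the neighbouring prenyl group is present.

Step 6
Reactants: 15 3,4-diacetoxybenzoic acid
Product: 18 allyl 3-(3,4-diacetoxyphenyl)-3-oxopropanoate, via acid chloride 16 (not isolated), via acyl Meldrum's acid 17 (not isolated)
Conditions: (COCl)2, DMF (cat.), CH2Cl2, 0 °C → rt; Meldrum's acid, pyridine, CH2Cl2, 0 °C; allyl alcohol, toluene, 85 °C
Reagents that add atoms: Meldrum's acid (2,2-dimethyl-1,3-dioxane-4,6-dione), CC1(C)OC(=O)CC(=O)O1; allyl alcohol, C=CCO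
Why: C-Acylation of Meldrum's acid followed by thermal alcoholysis with loss of acetone and carbon dioxide is a standard β-keto ester synthesis; no step uses a nucleophile strong enough to attack the aryl acetates.

Step 7
Reactants: 18 allyl 3-(3,4-diacetoxyphenyl)-3-oxopropanoate
Product: 19 allyl (3R)-3-(3,4-diacetoxyphenyl)-3-hydroxypropanoate
Conditions: RuCl[(R,R)-TsDPEN](p-cymene) (1 mol %), HCO2H/Et3N (5:2), EtOAc, rt
Reagents that add atoms: none
Why: Noyori asymmetric transfer hydrogenation of an aryl ketone; the CH/π contact between the cymene ligand and the aryl ring fixes the face of hydride delivery, and the (R,R)-ligand is expected to give the (R)-carbinol. The weakly acidic medium should leave aryl acetates and the allyl ester intact.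

Step 8
Reactants: 14 5-isopropoxy-3-methoxy-2-(3-methylbut-2-enyl)phenol; 19 allyl (3R)-3-(3,4-diacetoxyphenyl)-3-hydroxypropanoate
Product: 20 allyl (3S)-3-(3,4-diacetoxyphenyl)-3-[5-isopropoxy-3-methoxy-2-(3-methylbut-2-enyl)phenoxy]propanoate
Conditions: PPh3, DIAD (slow addition), toluene, 0 °C → rt
Reagents that add atoms: none
Why: Mitsunobu etherification: the phenoxide displaces the alkoxyphosphonium group by SN2 with inversion, turning the (R)-carbinol into the (S)-aryl ether that becomes C2. The electron-poor diacetoxyphenyl group disfavours ionisation, so the inversion should be clean.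

Step 9
Reactants: 20 allyl (3S)-3-(3,4-diacetoxyphenyl)-3-[5-isopropoxy-3-methoxy-2-(3-methylbut-2-enyl)phenoxy]propanoate
Product: 21 (3S)-3-(3,4-diacetoxyphenyl)-3-[5-isopropoxy-3-methoxy-2-(3-methylbut-2-enyl)phenoxy]propanoic acid
Conditions: Pd(PPh3)4 (5 mol %), PhNHMe, THF, rt
Reagents that add atoms: none
Why: Tsuji–Trost deallylation: zerovalent palladium ionises the allyl ester and the allyl group is captured by N-methylaniline, which is too weak a nucleophile and base to attack the aryl acetates or to eliminate the β-aryloxy group; the isolated prenyl alkene is inert.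

Step 10
Reactants: 21 (3S)-3-(3,4-diacetoxyphenyl)-3-[5-isopropoxy-3-methoxy-2-(3-methylbut-2-enyl)phenoxy]propanoic acid
Product: 23 (2S)-3',4'-diacetoxy-5-isopropoxy-7-methoxy-8-(3-methylbut-2-enyl)flavanone, via mixed anhydride 22 (not isolated)
Conditions: (CF3CO)2O, CH2Cl2, 0 °C → rt
Reagents that add atoms: none
Why: Intramolecular Friedel–Crafts acylation through the mixed anhydride 22: C4a is the only free carbon ortho to the ether oxygen and is activated by O1, O5 and O7, so ring C closes in one sense only. C2 is not involved, the acetylated ring B resists acid ionisation of the C2–O bond, and the prenyl group has no free phenol beside it.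

Step 11
Reactants: 23 (2S)-3',4'-diacetoxy-5-isopropoxy-7-methoxy-8-(3-methylbut-2-enyl)flavanone
Product: 24 (2S)-3',4'-diacetoxy-5-hydroxy-7-methoxy-8-(3-methylbut-2-enyl)flavanone
Conditions: BCl3, CH2Cl2, −78 → −20 °C; aq. NaHCO3
Reagents that add atoms: none
Why: Chelation-directed ether cleavage: boron bound between C4=O and O5 expels the secondary alkyl group as 2-chloropropane at low temperature. The non-chelated methyl ether at O7, the aryl acetates and the alkene should not react under these conditions.

Step 12
Reactants: 24 (2S)-3',4'-diacetoxy-5-hydroxy-7-methoxy-8-(3-methylbut-2-enyl)flavanone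
Product: 25 (2S)-5,3',4'-trihydroxy-7-methoxy-8-(3-methylbut-2-enyl)flavanone
Conditions: HCl (0.5 M in MeOH), 0 °C → rt
Reagents that add atoms: none
Why: Acid-catalysed methanolysis of the two aryl acetates; avoiding base excludes ring opening by β-elimination (racemisation of C2) and autoxidation of the catechol, and the prenyl group, flanked only by ether oxygens, cannot cyclise.

## Compound list

1 | 3-ethoxycyclobut-2-en-1-one | CCOC1=CC(=O)C1 | starting material
2 | 3-isopropoxycyclobut-2-en-1-one | CC(C)OC1=CC(=O)C1 | intermediate
3 | ethyl 4-methylpent-3-enoate | CC(C)=CCC(=O)OCC | starting material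
4 | chlorotriisopropylsilane | CC(C)[Si](Cl)(C(C)C)C(C)C | starting material
5 | lithium 1,1-dibromo-5-methylhexa-1,4-dien-2-olate | CC(C)=CCC([O-])=C(Br)Br.[Li+] | intermediate
6 | lithium 5-methylhex-4-en-1-yn-1-olate | CC(C)=CCC#C[O-].[Li+] | intermediate
7 | triisopropyl[(5-methylhex-4-en-1-yn-1-yl)oxy]silane | CC(C)=CCC#CO[Si](C(C)C)(C(C)C)C(C)C | intermediate
8 | 3-isopropoxybuta-1,3-dien-1-one | O=C=CC(=C)OC(C)C | intermediate
9 | 4-(1-isopropoxyvinyl)-2-(3-methylbut-2-enyl)-3-(triisopropylsilyloxy)cyclobut-2-en-1-one | O=C1C(CC=C(C)C)=C(O[Si](C(C)C)(C(C)C)C(C)C)C1C(=C)OC(C)C | intermediate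
10 | (3E)-5-isopropoxy-2-(3-methylbut-2-enyl)-3-(triisopropylsilyloxy)hexa-1,3,5-trien-1-one | O=C=C(CC=C(C)C)/C(O[Si](C(C)C)(C(C)C)C(C)C)=C\C(=C)OC(C)C | intermediate
11 | 5-isopropoxy-2-(3-methylbut-2-enyl)-3-(triisopropylsilyloxy)cyclohexa-2,4-dien-1-one | O=C1C(CC=C(C)C)=C(O[Si](C(C)C)(C(C)C)C(C)C)C=C(OC(C)C)C1 | intermediate
12 | 5-isopropoxy-2-(3-methylbut-2-enyl)-3-(triisopropylsilyloxy)phenol | Oc1cc(OC(C)C)cc(O[Si](C(C)C)(C(C)C)C(C)C)c1CC=C(C)C | intermediate
13 | triisopropyl[5-isopropoxy-3-methoxy-2-(3-methylbut-2-enyl)phenoxy]silane | COc1cc(OC(C)C)cc(O[Si](C(C)C)(C(C)C)C(C)C)c1CC=C(C)C | intermediate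
14 | 5-isopropoxy-3-methoxy-2-(3-methylbut-2-enyl)phenol | COc1cc(OC(C)C)cc(O)c1CC=C(C)C | intermediate
15 | 3,4-diacetoxybenzoic acid | CC(=O)Oc1ccc(C(=O)O)cc1OC(C)=O | starting material
16 | 3,4-diacetoxybenzoyl chloride | CC(=O)Oc1ccc(C(Cl)=O)cc1OC(C)=O | intermediate
17 | 5-[(3,4-diacetoxyphenyl)(hydroxy)methylene]-2,2-dimethyl-1,3-dioxane-4,6-dione | CC(=O)Oc1ccc(C(O)=C2C(=O)OC(C)(C)OC2=O)cc1OC(C)=O | intermediate
18 | allyl 3-(3,4-diacetoxyphenyl)-3-oxopropanoate | C=CCOC(=O)CC(=O)c1ccc(OC(C)=O)c(OC(C)=O)c1 | intermediate
19 | allyl (3R)-3-(3,4-diacetoxyphenyl)-3-hydroxypropanoate | C=CCOC(=O)C[C@@H](O)c1ccc(OC(C)=O)c(OC(C)=O)c1 | intermediate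
20 | allyl (3S)-3-(3,4-diacetoxyphenyl)-3-[5-isopropoxy-3-methoxy-2-(3-methylbut-2-enyl)phenoxy]propanoate | C=CCOC(=O)C[C@H](Oc1cc(OC(C)C)cc(OC)c1CC=C(C)C)c1ccc(OC(C)=O)c(OC(C)=O)c1 | intermediate
21 | (3S)-3-(3,4-diacetoxyphenyl)-3-[5-isopropoxy-3-methoxy-2-(3-methylbut-2-enyl)phenoxy]propanoic acid | OC(=O)C[C@H](Oc1cc(OC(C)C)cc(OC)c1CC=C(C)C)c1ccc(OC(C)=O)c(OC(C)=O)c1 | intermediate
22 | mixed anhydride of acid 21 and trifluoroacetic acid | O=C(C[C@H](Oc1cc(OC(C)C)cc(OC)c1CC=C(C)C)c1ccc(OC(C)=O)c(OC(C)=O)c1)OC(=O)C(F)(F)F | intermediate
23 | (2S)-3',4'-diacetoxy-5-isopropoxy-7-methoxy-8-(3-methylbut-2-enyl)flavanone | COc1cc(OC(C)C)c2c(c1CC=C(C)C)O[C@H](c1ccc(OC(C)=O)c(OC(C)=O)c1)CC2=O | intermediate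
24 | (2S)-3',4'-diacetoxy-5-hydroxy-7-methoxy-8-(3-methylbut-2-enyl)flavanone | COc1cc(O)c2c(c1CC=C(C)C)O[C@H](c1ccc(OC(C)=O)c(OC(C)=O)c1)CC2=O | intermediate
25 | (2S)-5,3',4'-trihydroxy-7-methoxy-8-(3-methylbut-2-enyl)flavanone (CNP0294928.1) | COc1cc(O)c2c(c1CC=C(C)C)O[C@H](c1ccc(O)c(O)c1)CC2=O | target

## Step count and least certain steps

Total: 12 steps. Longest linear sequence: 9 steps (step 1 or step 2, then steps 3, 4, 5, 8, 9, 10, 11, 12).

**Step 3 (key step).** The vinylogous-ester stabilisation of 2 may slow its electrocyclic opening. At the temperature then needed, 7 could isomerise by a 1,3-shift of silicon from oxygen to carbon, or 8 could oligomerise or acylate the product phenol. The fallback sets out from 7 and makes the same vinylketene 8 cold by 1,4-dehydrochlorination: (E)-3-isopropoxybut-2-enoyl chloride F1 is treated with Et3N in the presence of 7 at 0 °C to room temperature. The [2+2] addition should then give 9, which needs only gentle heating (about 80 °C) to pass through 10 and 11; the route is rejoined at 9 and so at 12.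

**Step 8.** The activated β-hydroxy ester may eliminate toward the conjugated ester faster than the ortho-substituted phenol substitutes, and acetyl transfer from ring B to the phenoxide is possible. The fallback sets out from 19, uses 14 unchanged and removes the acidic α-hydrogens before the etherification:
- deallylation of 19 (Pd(PPh3)4, PhNHMe) gives (3R)-3-(3,4-diacetoxyphenyl)-3-hydroxypropanoic acid F2;
- BH3·SMe2 in THF at 0 °C, which reduces acids in preference to aryl esters, gives (1R)-1-(3,4-diacetoxyphenyl)propane-1,3-diol F3;
- silylation of the primary hydroxyl (t-BuMe2SiCl, imidazole, −20 °C) gives (1R)-3-(tert-butyldimethylsilyloxy)-1-(3,4-diacetoxyphenyl)propan-1-ol F4;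
- Mitsunobu coupling of F4 with 14 (PPh3, DIAD) gives, with inversion, the (S)-configured silyl ether F5;
- HF·pyridine frees (3S)-3-(3,4-diacetoxyphenyl)-3-[5-isopropoxy-3-methoxy-2-(3-methylbut-2-enyl)phenoxy]propan-1-ol F6;
- oxidation with TEMPO (cat.) and PhI(OAc)2 in aqueous MeCN rejoins the route at 21.

**Step 1.** Acid may cleave the strained ring by attack of the alcohol at the carbonyl instead of exchanging the alkoxy group, or the exchange may stall at equilibrium. The fallback sets out from 1: hydrolysis with cold dilute aqueous HCl gives cyclobutane-1,3-dione F7, and its acidic enol is O-alkylated with 2-propanol under Mitsunobu conditions (PPh3, DIAD), returning to the route at 2.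

**Step 10.** The trifluoroacetic acid released may protonate the prenyl alkene (addition or double-bond migration), or the mixed anhydride may acylate C6 of a second molecule. The fallback sets out from 21 and replaces the acylium route by amide activation. Coupling with Me2NH·HCl (EDC, HOBt, i-Pr2NEt, 0 °C) gives the N,N-dimethylamide F8. Tf2O with 2-fluoropyridine in CH2Cl2 (−78 → 0 °C) converts F8 into an iminium triflate that C4a attacks in a buffered medium, and aqueous NaHCO3 hydrolysis of the cyclic iminium returns to the route at 23.

**Step 2.** The doubly activated α-hydrogens of the β,γ-unsaturated ester 3 may be removed by the amide base or the carbenoid, leading to enolisation, double-bond migration and self-condensation instead of carbonyl addition. The fallback sets out from chlorosilane 4 and reaches the ynolate by oxidation of an acetylide. 5-Methylhex-4-en-1-yne F9 (from copper-catalysed coupling of prenyl bromide with ethynylmagnesium bromide) is lithiated with n-BuLi and oxidised with lithium tert-butyl peroxide (t-BuOOH, LiN(SiMe3)2) in THF at −78 → 0 °C. This gives ynolate 6, which is silylated with 4 to rejoin the route at 7.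

## Further compounds

F1 | step 3 | (E)-3-isopropoxybut-2-enoyl chloride | C/C(OC(C)C)=C\C(Cl)=O
F2 | step 8 | (3R)-3-(3,4-diacetoxyphenyl)-3-hydroxypropanoic acid | OC(=O)C[C@@H](O)c1ccc(OC(C)=O)c(OC(C)=O)c1
F3 | step 8 | (1R)-1-(3,4-diacetoxyphenyl)propane-1,3-diol | OCC[C@@H](O)c1ccc(OC(C)=O)c(OC(C)=O)c1
F4 | step 8 | (1R)-3-(tert-butyldimethylsilyloxy)-1-(3,4-diacetoxyphenyl)propan-1-ol | CC(C)(C)[Si](C)(C)OCC[C@@H](O)c1ccc(OC(C)=O)c(OC(C)=O)c1
F5 | step 8 | tert-butyl{(3S)-3-(3,4-diacetoxyphenyl)-3-[5-isopropoxy-3-methoxy-2-(3-methylbut-2-enyl)phenoxy]propoxy}dimethylsilane | CC(C)(C)[Si](C)(C)OCC[C@H](Oc1cc(OC(C)C)cc(OC)c1CC=C(C)C)c1ccc(OC(C)=O)c(OC(C)=O)c1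
F6 | step 8 | (3S)-3-(3,4-diacetoxyphenyl)-3-[5-isopropoxy-3-methoxy-2-(3-methylbut-2-enyl)phenoxy]propan-1-ol | OCC[C@H](Oc1cc(OC(C)C)cc(OC)c1CC=C(C)C)c1ccc(OC(C)=O)c(OC(C)=O)c1
F7 | step 1 | cyclobutane-1,3-dione | O=C1CC(=O)C1
F8 | step 10 | (3S)-3-(3,4-diacetoxyphenyl)-3-[5-isopropoxy-3-methoxy-2-(3-methylbut-2-enyl)phenoxy]-N,N-dimethylpropanamide | CN(C)C(=O)C[C@H](Oc1cc(OC(C)C)cc(OC)c1CC=C(C)C)c1ccc(OC(C)=O)c(OC(C)=O)c1
F9 | step 2 | 5-methylhex-4-en-1-yne | CC(C)=CCC#C
A1 | alternative 1 | (2S)-3',4'-bis(tert-butyldimethylsilyloxy)-5-hydroxy-7-methoxy-8-(3-methylbut-2-enyl)flavanone | COc1cc(O)c2c(c1CC=C(C)C)O[C@H](c1ccc(O[Si](C)(C)C(C)(C)C)c(O[Si](C)(C)C(C)(C)C)c1)CC2=O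
A2 | alternative 1 | (2S)-5-bromo-2-[3,4-bis(tert-butyldimethylsilyloxy)phenyl]-2,3-dihydro-4H-pyran-4-one | BrC1=CO[C@H](c2ccc(O[Si](C)(C)C(C)(C)C)c(O[Si](C)(C)C(C)(C)C)c2)CC1=O
A3 | alternative 1 | [(1,3-dimethoxy-7-methylocta-1,3,6-trien-1-yl)oxy]trimethylsilane | COC(O[Si](C)(C)C)=CC(OC)=CCC=C(C)C
A4 | alternative 2 | (2S)-7-methoxy-3',4'-bis(methoxymethoxy)-8-(3-methylbut-2-enyl)-5-(triisopropylsilyloxy)flavanone | COc1cc(O[Si](C(C)C)(C(C)C)C(C)C)c2c(c1CC=C(C)C)O[C@H](c1ccc(OCOC)c(OCOC)c1)CC2=O
A5 | alternative 2 | (3S)-1-[2-fluoro-4-methoxy-3-(3-methylbut-2-enyl)-6-(triisopropylsilyloxy)phenyl]-3-hydroxy-3-[3,4-bis(methoxymethoxy)phenyl]propan-1-one | COc1cc(O[Si](C(C)C)(C(C)C)C(C)C)c(C(=O)C[C@H](O)c2ccc(OCOC)c(OCOC)c2)c(F)c1CC=C(C)C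
A6 | alternative 3 | (2S)-5,3',4'-triacetoxy-7-methoxy-8-(3-methylbut-2-enyl)flavanone | COc1cc(OC(C)=O)c2c(c1CC=C(C)C)O[C@H](c1ccc(OC(C)=O)c(OC(C)=O)c1)CC2=O
A7 | alternative 3 | (3S)-3-[5-acetoxy-3-methoxy-2-(3-methylbut-2-enyl)phenoxy]-3-(3,4-diacetoxyphenyl)propanoic acid | OC(=O)C[C@H](Oc1cc(OC(C)=O)cc(OC)c1CC=C(C)C)c1ccc(OC(C)=O)c(OC(C)=O)c1
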